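**Retrosynthetic overview**
- The two MOM ethers come off in the flask of the last step. The key cut is C2–C1' of the side chain, giving a chromon-2-yl carbanion and a C20 primary bromide.
- Both of these carbons are natively electrophilic. C2 is the acceptor (latent acyl) carbon of the pyranone, so it is used as an α-metalated enol ether, which is a masked acyl anion or β-acylvinyl anion.
- The 2,3-unsubstituted chromone comes from an o-hydroxyacetophenone and a one-carbon unit (amide acetal).
- The acetophenone comes from phloroacetophenone by double C-methylation and selective bis-MOM protection.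
- Ring order: the benzene ring is bought, the pyranone (the only ring made) is closed in step 3, and the chain is attached last. This allows a cheap even-numbered C20 halide instead of a C21 acid.

Assumption: the target has no stereocentre and is achiral, so there is no enantiomer to control. The side chain is read as unbranched icosyl (C20).

**Step 1**
Reactants: 1 2',4',6'-trihydroxyacetophenone; 2 iodomethane
Product: 3 1-(2,4,6-trihydroxy-3,5-dimethylphenyl)ethan-1-one
Conditions: MeI (2.1 equiv), NaOMe (2.1 equiv), MeOH, 0 → 45 °C; crystallise or chromatograph away the mono- and gem-trimethyl products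
Reagents that add atoms: iodomethane (CI)
Why: In a protic solvent the hydrogen-bonded phloroglucinolate is alkylated at carbon rather than oxygen (nuclear C-methylation of an ambident phenolate, SN2), and limiting MeI and base to two equivalents stops at the aromatic 3,5-dimethyl stage; no stereocentre is formed.

**Step 2**
Reactants: 3 1-(2,4,6-trihydroxy-3,5-dimethylphenyl)ethan-1-one; 4 chloromethyl methyl ether
Product: 5 1-[2-hydroxy-4,6-bis(methoxymethoxy)-3,5-dimethylphenyl]ethan-1-one
Conditions: MOMCl (2.2 equiv), K2CO3 (3 equiv), acetone, 0 °C → reflux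
Reagents that add atoms: chloromethyl methyl ether (COCCl)
Why: In this Williamson-type O-alkylation (acetal protection) the 4-OH and one ortho OH react, while the remaining ortho OH is hydrogen-bonded to the acetyl carbonyl, is much less acidic and nucleophilic, and stays free for the ring closure.

**Step 3**
Reactants: 5 1-[2-hydroxy-4,6-bis(methoxymethoxy)-3,5-dimethylphenyl]ethan-1-one; 6 N,N-dimethylformamide dimethyl acetal
Product: 8 5,7-bis(methoxymethoxy)-6,8-dimethyl-4H-chromen-4-one, via enaminone 7 (not isolated)
Conditions: DMF-DMA (3 equiv), toluene, 100 °C; evaporate; AcOH (5 equiv), CH2Cl2, 40 °C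
Reagents that add atoms: N,N-dimethylformamide dimethyl acetal (CN(C)C(OC)OC)
Why: Amide-acetal condensation on the methyl ketone gives the (E)-enaminone, whose free phenol closes the ring by 6-endo oxa-Michael addition and loss of Me2NH (enaminone chromone synthesis) under acid too weak to cleave aryl MOM ethers.

**Step 4**
Reactants: 8 5,7-bis(methoxymethoxy)-6,8-dimethyl-4H-chromen-4-one; 9 1-bromoicosane
Product: 12 5,7-dihydroxy-2-icosyl-6,8-dimethyl-4H-chromen-4-one, via bis(chromon-2-yl)zinc 10 (not isolated), via MOM-protected 2-icosylchromone 11 (not isolated)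
Conditions: TMP2Zn·2MgCl2·2LiCl (0.6 equiv, commercial solution), THF, −20 → 25 °C, 1 h; then 9 (1.3 equiv), Pd-PEPPSI-IPr (2 mol %), LiBr, THF/NMP 2:1, 25 → 50 °C; then MeOH, conc. HCl, 60 °C
Reagents that add atoms: 1-bromoicosane (CCCCCCCCCCCCCCCCCCCCBr)
Why: Proposed new method: with MgCl2 occupying the C4 carbonyl, the TMP-zinc amide cannot be directed to C3 and removes the most acidic C2–H next to the ring oxygen, which turns the natively electrophilic C2 into a covalent α-zincated enol ether (masked acyl anion/β-acylvinyl anion) that neither ring-opens nor adds to a second chromone, and a bulky Pd–NHC catalyst that takes up primary alkyl bromides by SN2-type oxidative addition and reductively eliminates faster than β-hydride elimination then joins it to the equally electrophilic C1 of 9, after which HCl/MeOH transacetalises both MOM groups; the closest known reaction types are the Lewis-acid-directed C2 zincation/aryl Negishi coupling of 5,7-dialkoxychromones and the alkyl-halide Negishi coupling of aryl- and alkenylzinc reagents, and no stereocentre is formed.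

**Compound list**
1 | 2',4',6'-trihydroxyacetophenone (phloroacetophenone) | CC(=O)c1c(O)cc(O)cc1O | starting material
2 | iodomethane | CI | starting material
3 | 1-(2,4,6-trihydroxy-3,5-dimethylphenyl)ethan-1-one | CC(=O)c1c(O)c(C)c(O)c(C)c1O | intermediate
4 | chloromethyl methyl ether | COCCl | starting material
5 | 1-[2-hydroxy-4,6-bis(methoxymethoxy)-3,5-dimethylphenyl]ethan-1-one | CC(=O)c1c(O)c(C)c(OCOC)c(C)c1OCOC | intermediate
6 | N,N-dimethylformamide dimethyl acetal | CN(C)C(OC)OC | starting material
7 | (E)-3-(dimethylamino)-1-[2-hydroxy-4,6-bis(methoxymethoxy)-3,5-dimethylphenyl]prop-2-en-1-one | CN(C)/C=C/C(=O)c1c(O)c(C)c(OCOC)c(C)c1OCOC | intermediate (not isolated)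
8 | 5,7-bis(methoxymethoxy)-6,8-dimethyl-4H-chromen-4-one | O=c1ccoc2c(C)c(OCOC)c(C)c(OCOC)c12 | intermediate
9 | 1-bromoicosane | CCCCCCCCCCCCCCCCCCCCBr | starting material
10 | bis[5,7-bis(methoxymethoxy)-6,8-dimethyl-4-oxo-4H-chromen-2-yl]zinc (MgCl2/LiCl complex) | COCOc1c(C)c(OCOC)c2c(=O)cc([Zn]c3cc(=O)c4c(OCOC)c(C)c(OCOC)c(C)c4o3)oc2c1C | intermediate (not isolated)
11 | 2-icosyl-5,7-bis(methoxymethoxy)-6,8-dimethyl-4H-chromen-4-one | CCCCCCCCCCCCCCCCCCCCc1cc(=O)c2c(OCOC)c(C)c(OCOC)c(C)c2o1 | intermediate (not isolated)
12 | 5,7-dihydroxy-2-icosyl-6,8-dimethyl-4H-chromen-4-one | CCCCCCCCCCCCCCCCCCCCc1cc(=O)c2c(O)c(C)c(O)c(C)c2o1 | target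

**Totals**
Total step count: 4. Longest linear sequence: 4.

**Steps most likely to fail**

Step 4 is the riskiest. The electron-poor vinylzinc may transmetalate too slowly, so the alkylpalladium species decays by β-hydride elimination to icosene and 8 is recovered. The fallback sets out from 8 and 9 and swaps the roles of the two partners. Compound 8 is zincated to 10 as before and quenched with I2 to give 2-iodo-5,7-bis(methoxymethoxy)-6,8-dimethyl-4H-chromen-4-one F1. Compound 9 is converted with Zn dust and LiCl in THF into icosylzinc bromide F2. PdCl2(dppf)-catalysed coupling of the activated vinyl iodide with the alkylzinc then gives 11. The route is rejoined at 11, which is treated with HCl/MeOH as in the last part of step 4.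

Step 1 may give a poorly separable mixture of mono-, di- and dearomatised gem-trimethyl products. The fallback sets out from 1 and installs each carbon as an aminomethyl group that cannot add twice at the same position. A double Mannich reaction (aq. CH2O, aq. Me2NH, EtOH, rt) gives 1-{3,5-bis[(dimethylamino)methyl]-2,4,6-trihydroxyphenyl}ethan-1-one F3. Hydrogenolysis of its benzylic C–N bonds (H2 4 bar, Pd/C, MeOH/AcOH, 60 °C, through the o-quinone methides) gives the two methyl groups. The route is rejoined at 3.

In step 3 the condensation at the di-ortho-substituted acetyl group may be sluggish, or the labile MOM ether beside the carbonyl may be lost during the acid-promoted closure. The fallback sets out from 3 and closes the ring before any protecting group is present. Triethyl orthoformate and 70% HClO4, followed by hot water (benzopyrylium salt route), give 5,7-dihydroxy-6,8-dimethyl-4H-chromen-4-one F4. This is then bis-protected with 4 (NaH, DMF, 0 °C → rt). The route is rejoined at 8.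

**Further compounds**
F1 | step 4 | 2-iodo-5,7-bis(methoxymethoxy)-6,8-dimethyl-4H-chromen-4-one | COCOc1c(C)c(OCOC)c2c(=O)cc(I)oc2c1C
F2 | step 4 | icosylzinc bromide | CCCCCCCCCCCCCCCCCCCC[Zn]Br
F3 | step 1 | 1-{3,5-bis[(dimethylamino)methyl]-2,4,6-trihydroxyphenyl}ethan-1-one | CC(=O)c1c(O)c(CN(C)C)c(O)c(CN(C)C)c1O
F4 | step 3 | 5,7-dihydroxy-6,8-dimethyl-4H-chromen-4-one | O=c1ccoc2c(C)c(O)c(C)c(O)c12
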